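Temperature and time were given for south-east and north-west, so what I set out to reckon from the two earlier runs was the share of target in each flask at that time, and which flask wins.

common to all: first nucleophile 12.1 mM; second nucleophile 12.1 mM

| run | substrate | temperature | remark | time |
|---|---|---|---|---|
| elm | 4.5 mM | 4 °C | run made earlier |  |
| ash | 7.4 mM | 12 °C | run made earlier |  |
| south-east | 11 mM | 0 °C |  | 3.0 d |
| north-west | 6.0 mM | 15 °C |  | 3.0 d |

elm run (percent of the substrate charged)

| time / d | target / % | other capture product / % |
|---|---|---|
| 0.500 | 39 | 47 |
| 1.04 | 31 | 51 |
| 1.67 | 23 | 49 |
| 2.08 | 19 | 50 |
| 2.50 | 16 | 51 |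
| 3.00 | 13 | 51 |

ash run (percent of the substrate charged)

| time / h | target / % | other capture product / % |
|---|---|---|
| 3.00 | 41 | 46 |
| 8.00 | 37 | 45 |
| 15.0 | 28 | 50 |
| 20.0 | 26 | 51 |
| 30.0 | 21 | 49 |
| 40.0 | 17 | 51 |

(readings scatter by 1.5 percentage points)

* the winner by share of target in all that became target or other capture product or over-reaction product or side product; "neither" if no more than 2 percentage points parts them (south-east / north-west / neither)
* share of target in all that became target or other capture product or over-reaction product or side product, south-east
* share of target in all that became target or other capture product or over-reaction product or side product, north-west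

- in percentages every species weighs as the substrate in it: one side product counts as two
- the numbers in the tables scatter by 1.5 percentage points (one standard deviation)

In the elm run the other capture product stayed near 51 % while the target kept falling, so I took capture as over early and the target as lost afterwards. I let 49.0 % of the substrate go to the target side, and I assumed that each target made takes one first nucleophile and each target over-reacted takes one more. Target and c(first nucleophile) then fall together, mM for mM, and their difference stays constant. This difference, the charge less twice the target side, I call the spare first nucleophile: 1.32 mM in south-east.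

The falling target, reckoned with each run's spare, gave an over-reaction constant of 0.0503 mM⁻¹ d⁻¹ in elm and 0.0836 mM⁻¹ d⁻¹ in ash. With the same factor per degree, that made 0.0390 mM⁻¹ d⁻¹ for south-east and 0.101 mM⁻¹ d⁻¹ for north-west.

I then went two ways to south-east, taking the substrate as spent. Holding c(first nucleophile) at its level after capture, the pseudo-first-order way, gave 22.4 %. Letting it fall with the target, by the second-order law, gave 26.5 %. The first way cheats in south-east, where the spare is smaller than the 5.39 mM of target, so I kept the second. For north-west, with a spare of 6.22 mM, it gave 5.29 %.

The forecast named south-east, with 20 % and 6.5 %, taking the decay as “first order in the remaining nucleophile”. Its south-east figure is lower than mine, and its north-west figure higher.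

The flask gives south-east, at 28.4 % against 8.17 % for north-west. South-east still held 32.0 % of its first nucleophile at 3.00 d, which is 3.88 mM, with 0.790 mM of decomposed reagent formed. The spare plus the target found comes to 4.44 mM, which is more than the first nucleophile found.

    second nucleophile + intermediate → other capture product (k = 20.0 M⁻¹ h⁻¹, Ea = 62.0 kJ mol⁻¹)
    substrate → intermediate (k = 0.530 h⁻¹, Ea = 90.0 kJ mol⁻¹)
    first nucleophile → decomposed reagent (k = 0.00200 h⁻¹, Ea = 101 kJ mol⁻¹)
    first nucleophile + intermediate → target (k = 20.0 M⁻¹ h⁻¹, Ea = 63.0 kJ mol⁻¹)
    substrate + intermediate → side product (k = 2.60 M⁻¹ h⁻¹, Ea = 63.0 kJ mol⁻¹)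
    first nucleophile + target → over-reaction product (k = 1.50 M⁻¹ h⁻¹, Ea = 67.0 kJ mol⁻¹)
    (constants at 0 °C)

With 48 mM of first nucleophile in the south-east flask, and the target side taken in proportion to the charges at 79.9 %, the spare is 30.4 mM. The same law then gives 1.78 %, and the computed flask gives 3.23 %.

The readings were computed with made-up constants; the scatter is artificial.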